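**Assumptions**
- The SMILES is taken literally. In germacrane position labels (C1 ketone, C4–C5 oxirane, C6 lactone CH–O, C8 propanoate, C10 acetate, C13 acetoxymethyl) it reads 4R,5S,6S,8S,10R, with a cis oxirane (C3 and C6 on the same side).
- The ligand enantiomer named in step 4 is the one expected to give 8S; if the sense of induction proves opposite, the mirror-image ligand is used. The catalyst enantiomer that gives 10R is used in step 9.

**Retrosynthetic overview**
1. Target ⇒ C10 tertiary alcohol (last acetylation) ⇒ C1–C10 bond by an intramolecular carbene-catalysed aldehyde–ketone acyloin addition (C1 as acyl anion equivalent); this closes the ten-membered ring and sets C10.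
2. The keto-aldehyde ⇒ one double ozonolysis of a prenyl/methallyl diene.
3. Butenolide (C6–C7 bond, C6 stereocentre) ⇒ a β-iodoacrylate-derived alkenylchromium (β-acylvinyl anion) adding to a cis-epoxy aldehyde, then lactonization.
4. Epoxy aldehyde ⇒ nerol (Sharpless epoxidation, oxidation); iodoacrylate ⇒ isoprenol-derived aldehyde + methyl propiolate (asymmetric alkynylation, propanoylation, iodide/formaldehyde halo-aldol).
5. Ring order: oxirane, then butenolide, then ten-membered carbocycle.

**Route**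

Step 1
Reactants: 1 nerol, (2Z)-3,7-dimethylocta-2,6-dien-1-ol
Product: 2 [(2S,3R)-3-methyl-3-(4-methylpent-3-en-1-yl)oxiran-2-yl]methanol
Conditions: Ti(OiPr)4 (10 mol%), L-(+)-diethyl tartrate (12 mol%), t-BuOOH, 4 Å sieves, CH2Cl2, −20 °C
Reagents that add atoms: tert-butyl hydroperoxide, CC(C)(C)OO
Why: Sharpless asymmetric epoxidation acts only on the allylic-alcohol alkene; the L-(+)-tartrate delivers oxygen to the face that gives 2S,3R (C5 S and C4 R of the target), and the Z alkene fixes the cis oxirane.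

Step 2
Reactants: 2 [(2S,3R)-3-methyl-3-(4-methylpent-3-en-1-yl)oxiran-2-yl]methanol
Product: 3 (2R,3R)-3-methyl-3-(4-methylpent-3-en-1-yl)oxirane-2-carbaldehyde
Conditions: TEMPO (2,2,6,6-tetramethylpiperidin-1-oxyl, 10 mol%), PhI(OAc)2, CH2Cl2, 0 °C to rt; used crude
Reagents that add atoms: none
Why: Oxoammonium (TEMPO/PhI(OAc)2) oxidation of the primary alcohol is neutral enough to leave the oxirane and the α-stereocentre untouched (the descriptor changes only because CHO outranks the ring carbon).

Step 3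
Reactants: 4 3-methylbut-3-en-1-ol (isoprenol)
Product: 5 3-methylbut-3-enal
Conditions: Dess–Martin periodinane (1,1,1-triacetoxy-1,1-dihydro-1,2-benziodoxol-3(1H)-one), NaHCO3, CH2Cl2, 0 °C; filtered solution used at once
Reagents that add atoms: none
Why: Buffered Dess–Martin oxidation gives the β,γ-unsaturated aldehyde without the acid or base that would isomerise it to the conjugated enal.

Step 4
Reactants: 5 3-methylbut-3-enal; 6 methyl propiolate
Product: 7 methyl (4S)-4-hydroxy-6-methylhept-6-en-2-ynoate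
Conditions: Me2Zn (3 equiv), (R,R)-ProPhenol [2,6-bis{[(2R)-2-(hydroxydiphenylmethyl)pyrrolidin-1-yl]methyl}-4-methylphenol, 10 mol%], Ph3P=O (20 mol%), toluene, 4 °C
Reagents that add atoms: none
Why: Zinc–ProPhenol catalysed asymmetric alkynylation, in which the dinuclear zinc alkynylide adds to one face of the aldehyde and so sets C8 (S) under ligand control.

Step 5
Reactants: 7 methyl (4S)-4-hydroxy-6-methylhept-6-en-2-ynoate
Product: 8 methyl (4S)-6-methyl-4-(propanoyloxy)hept-6-en-2-ynoate
Conditions: (EtCO)2O, pyridine, 4-(dimethylamino)pyridine (5 mol%), CH2Cl2, 0 °C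
Reagents that add atoms: propanoic anhydride, CCC(=O)OC(=O)CC
Why: Acyl-transfer esterification of the secondary propargylic alcohol installs the C8 propanoate with retention, before any other hydroxyl exists.

Step 6
Reactants: 8 methyl (4S)-6-methyl-4-(propanoyloxy)hept-6-en-2-ynoate
Product: 10 methyl (2Z,4S)-2-(acetoxymethyl)-3-iodo-6-methyl-4-(propanoyloxy)hepta-2,6-dienoate, via iodo alcohol 9 (not isolated)
Conditions: MgI2 (1.5 equiv), CH2O (gas from cracked paraformaldehyde, excess), CH2Cl2, −20 to 0 °C; then Ac2O, pyridine, 0 °C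
Reagents that add atoms: magnesium diiodide, [Mg+2].[I-].[I-]; formaldehyde, C=O; acetic anhydride, CC(=O)OC(C)=O
Why: Halo-aldol (β-iodo Morita–Baylis–Hillman-type) coupling, in which iodide adds to C7 and the magnesium iodo-allenolate takes formaldehyde at C11 on the side away from iodine; this net anti addition puts I cis to CO2Me (Z), the geometry needed for lactonization, and the magnesium alkoxide is acetylated in the same flask.

Step 7
Reactants: 10 methyl (2Z,4S)-2-(acetoxymethyl)-3-iodo-6-methyl-4-(propanoyloxy)hepta-2,6-dienoate; 3 (2R,3R)-3-methyl-3-(4-methylpent-3-en-1-yl)oxirane-2-carbaldehyde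
Product: 12 (1S)-1-[(2S)-4-(acetoxymethyl)-2-[(2S,3R)-3-methyl-3-(4-methylpent-3-en-1-yl)oxiran-2-yl]-5-oxo-2,5-dihydrofuran-3-yl]-3-methylbut-3-en-1-yl propanoate, via hydroxy ester 11 (not isolated)
Conditions: CrCl2 (4 equiv), NiCl2 (2 mol%), DMF, 23 °C; aq. NH4Cl work-up
Reagents that add atoms: none
Why: Nozaki–Hiyama–Kishi reaction, in which the alkenylchromium (a β-acylvinyl anion, i.e. the normally electrophilic acrylate β-carbon made nucleophilic) adds to the aldehyde anti to the oxirane C–O bond and past the C5 hydrogen (Felkin–Anh/Cornforth, reinforced by the cis substituent on the oxirane) to give 6S, and the chromium alkoxide cis to the ester closes the butenolide.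

Step 8
Reactants: 12 the butenolide diene of step 7
Product: 14 (1S)-1-[(2S)-4-(acetoxymethyl)-2-[(2S,3R)-3-methyl-3-(3-oxopropyl)oxiran-2-yl]-5-oxo-2,5-dihydrofuran-3-yl]-3-oxobutyl propanoate, via bis-ozonide 13 (not isolated)
Conditions: O3 (stopped at first excess), CH2Cl2, −78 °C; then PPh3, −78 °C to rt
Reagents that add atoms: ozone, [O-][O+]=O
Why: Ozonolysis cleaves the two electron-rich alkenes (prenyl end to the C1 aldehyde, methallyl end to the C10 methyl ketone) far faster than the electron-poor tetrasubstituted butenolide alkene, and no stereocentre is touched.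

Step 9
Reactants: 14 the keto aldehyde of step 8
Product: 15 (4R,5S,6S,8S,10R)-13-acetoxy-4,5-epoxy-10-hydroxy-1-oxo-8-(propanoyloxy)germacr-7(11)-en-12,6-olide
Conditions: cis-2-(pentafluorophenyl)-5a,10b-dihydro-4H,6H-indeno[2,1-b][1,2,4]triazolo[4,3-d][1,4]oxazin-2-ium tetrafluoroborate (20 mol%) of the enantiomeric series that gives 10R, iPr2NEt (20 mol%), toluene, 2 mM (syringe-pump addition of 14), 40 °C
Reagents that add atoms: none
Why: Proposed new method: the triazolylidene turns the C1 aldehyde into a nucleophilic enaminol (acyl anion equivalent) that adds to the C10 methyl ketone and is then released from the tertiary alkoxide to give the α-ketol; the cis oxirane and the butenolide act as two turn elements that bring C1 and C10 together, the chiral carbene selects the ketone face that puts the new hydroxyl syn to the C8 ester (10R), and because acyloin addition is reversible any 10-epimer can be re-equilibrated with the same catalyst; the closest known chemistry is the triazolium-catalysed enantioselective intramolecular crossed aldehyde–ketone benzoin reaction (five- and six-membered rings) and the carbene-catalysed macrocyclising Stetter reaction, extended here to a ten-membered ring.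

Step 10
Reactants: 15 the C10 tertiary alcohol of step 9
Product: 16 (4R,5S,6S,8S,10R)-10,13-diacetoxy-4,5-epoxy-1-oxo-8-(propanoyloxy)germacr-7(11)-en-12,6-olide (CNP0285168.2)
Conditions: Ac2O, 4-(dimethylamino)pyridine, Et3N, CH2Cl2, 25 °C
Reagents that add atoms: acetic anhydride, CC(=O)OC(C)=O
Why: Nucleophile-catalysed acylation of the only free hydroxyl, the tertiary α-ketol, occurs at oxygen with retention at C10 and gives the target.

**Compound list**

1 | nerol, (2Z)-3,7-dimethylocta-2,6-dien-1-ol | CC(C)=CCC/C(C)=C\CO | starting material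
2 | [(2S,3R)-3-methyl-3-(4-methylpent-3-en-1-yl)oxiran-2-yl]methanol | CC(C)=CCC[C@@]1(C)O[C@H]1CO | intermediate
3 | (2R,3R)-3-methyl-3-(4-methylpent-3-en-1-yl)oxirane-2-carbaldehyde | CC(C)=CCC[C@@]1(C)O[C@H]1C=O | intermediate
4 | 3-methylbut-3-en-1-ol | CC(=C)CCO | starting material
5 | 3-methylbut-3-enal | CC(=C)CC=O | intermediate
6 | methyl propiolate | COC(=O)C#C | starting material
7 | methyl (4S)-4-hydroxy-6-methylhept-6-en-2-ynoate | COC(=O)C#C[C@@H](O)CC(C)=C | intermediate
8 | methyl (4S)-6-methyl-4-(propanoyloxy)hept-6-en-2-ynoate | COC(=O)C#C[C@@H](OC(=O)CC)CC(C)=C | intermediate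
9 | methyl (2Z,4S)-2-(hydroxymethyl)-3-iodo-6-methyl-4-(propanoyloxy)hepta-2,6-dienoate (present as its magnesium alkoxide) | COC(=O)/C(CO)=C(\I)[C@@H](OC(=O)CC)CC(C)=C | intermediate (not isolated)
10 | methyl (2Z,4S)-2-(acetoxymethyl)-3-iodo-6-methyl-4-(propanoyloxy)hepta-2,6-dienoate | COC(=O)/C(COC(C)=O)=C(\I)[C@@H](OC(=O)CC)CC(C)=C | intermediate
11 | methyl (2E,4S)-2-(acetoxymethyl)-3-[(S)-hydroxy[(2S,3R)-3-methyl-3-(4-methylpent-3-en-1-yl)oxiran-2-yl]methyl]-6-methyl-4-(propanoyloxy)hepta-2,6-dienoate (present as its chromium alkoxide) | COC(=O)/C(COC(C)=O)=C(\[C@H](O)[C@@H]1O[C@]1(C)CCC=C(C)C)[C@@H](OC(=O)CC)CC(C)=C | intermediate (not isolated)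
12 | (1S)-1-[(2S)-4-(acetoxymethyl)-2-[(2S,3R)-3-methyl-3-(4-methylpent-3-en-1-yl)oxiran-2-yl]-5-oxo-2,5-dihydrofuran-3-yl]-3-methylbut-3-en-1-yl propanoate | CCC(=O)O[C@@H](CC(C)=C)C1=C(COC(C)=O)C(=O)O[C@@H]1[C@@H]2O[C@]2(C)CCC=C(C)C | intermediate
13 | bis(1,2,4-trioxolane) of 12 (both side-chain alkenes as ozonides; the two trioxolane carbons are diastereomer mixtures) | CCC(=O)O[C@@H](CC3(C)OOCO3)C1=C(COC(C)=O)C(=O)O[C@@H]1[C@@H]2O[C@]2(C)CCC4OOC(C)(C)O4 | intermediate (not isolated)
14 | (1S)-1-[(2S)-4-(acetoxymethyl)-2-[(2S,3R)-3-methyl-3-(3-oxopropyl)oxiran-2-yl]-5-oxo-2,5-dihydrofuran-3-yl]-3-oxobutyl propanoate | CCC(=O)O[C@@H](CC(C)=O)C1=C(COC(C)=O)C(=O)O[C@@H]1[C@@H]2O[C@]2(C)CCC=O | intermediate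
15 | (4R,5S,6S,8S,10R)-13-acetoxy-4,5-epoxy-10-hydroxy-1-oxo-8-(propanoyloxy)germacr-7(11)-en-12,6-olide | CCC(=O)O[C@H]1C[C@@](C)(O)C(=O)CC[C@@]2(C)O[C@H]2[C@H]2OC(=O)C(COC(C)=O)=C12 | intermediate
16 | (4R,5S,6S,8S,10R)-10,13-diacetoxy-4,5-epoxy-1-oxo-8-(propanoyloxy)germacr-7(11)-en-12,6-olide | CCC(=O)O[C@H]1C[C@@](C)(OC(C)=O)C(=O)CC[C@@]2(C)O[C@H]2[C@H]2OC(=O)C(COC(C)=O)=C12 | target

**Step count**
- Total: 10 steps.
- Longest linear sequence: 8 steps (4 → 5 → 7 → 8 → 10 → 12 → 14 → 15 → 16, steps 3–10). The nerol branch (steps 1–2) joins at step 7.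

**Steps most likely to fail, with fallbacks**

Step 9 (ring closure at C1–C10). The acyloin equilibrium for a ten-membered ring may be unfavourable, the aldehyde may oligomerise, the base may open the oxirane from the butenolide γ-position or eliminate the β-propanoate of the ketone, and the C10 configuration is not secured by precedent. The fallback closes the ring as an alkene and sets out from 12. Ring-closing metathesis between the methallyl and prenyl-type alkenes (second-generation Hoveyda–Grubbs catalyst, RuCl2(H2IMes)(=CH-C6H4-2-OiPr), toluene, 80 °C, 1 mM, isobutene expelled) gives the ten-membered 1(10)-cycloalkene F1. Dihydroxylation of this only electron-rich alkene with OsO4/N-methylmorpholine N-oxide from the outer face of the ring (a cinchona-type ligand can be added to reinforce the face) gives the 1,10-diol F2. Dess–Martin oxidation of the secondary C1 alcohol then gives 15, where the route is rejoined.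

Step 6 (iodide/formaldehyde halo-aldol). A β-substituted ynoate may react sluggishly, formaldehyde is an unusual acceptor here, and the Z geometry rests on kinetic anti addition. The fallback sets C13 and the alkene geometry separately through an enol triflate and sets out from 8. Hydration catalysed by (Ph3P)AuNTf2 in aqueous dioxane, with the propanoate carbonyl steering oxygen to C7, gives the β-keto ester F3. C-Alkylation of its sodium enolate with 4-methoxybenzyl chloromethyl ether gives the C13 ether F4. NaH then Tf2O traps the chelated Z enolate as the enol triflate F5, with TfO cis to CO2Me. CrCl2/NiCl2 coupling of F5 with 3 and lactonization give the 13-O-(4-methoxybenzyl) butenolide F6. DDQ frees the primary alcohol F7, and Ac2O/pyridine gives 12, where the route is rejoined.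

Step 7 (alkenylchromium addition and lactonization). The tetrasubstituted alkenylchromium may add slowly to the α-branched aldehyde, may lose the allylic propanoate to give an allene, or may give poor selectivity at C6. The fallback makes the C6–C7 bond by acylation and sets C6 by reduction; it sets out from 3 and uses 10 as the partner. NaClO2/NaH2PO4/2-methylbut-2-ene gives the epoxy acid F8. 2,2'-Dipyridyl disulfide/PPh3 gives the S-2-pyridyl thioester F9. Nickel-catalysed reductive coupling of F9 with 10 (NiBr2·glyme, 4,4'-di-tert-butyl-2,2'-bipyridine, Cp2ZrCl2, Zn, 1,3-dimethyl-2-imidazolidinone) gives the α,β-epoxy ketone F10. Zn(BH4)2 in Et2O at −20 °C reduces the zinc chelate of ketone and oxirane oxygen to the erythro (6S) alcohol, which lactonizes to 12, where the route is rejoined.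

**Further compounds**

F1 | step 9 | (4R,5S,6S,8S)-13-acetoxy-4,5-epoxy-8-(propanoyloxy)germacra-1(10),7(11)-dien-12,6-olide (C1=C10 geometry not fixed) | CCC(=O)O[C@H]1CC(C)=CCC[C@@]2(C)O[C@H]2[C@H]2OC(=O)C(COC(C)=O)=C12
F2 | step 9 | (4R,5S,6S,8S,10R)-13-acetoxy-4,5-epoxy-1,10-dihydroxy-8-(propanoyloxy)germacr-7(11)-en-12,6-olide (C1 configuration not fixed) | CCC(=O)O[C@H]1C[C@@](C)(O)C(O)CC[C@@]2(C)O[C@H]2[C@H]2OC(=O)C(COC(C)=O)=C12
F3 | step 6 | methyl (4S)-6-methyl-3-oxo-4-(propanoyloxy)hept-6-enoate | COC(=O)CC(=O)[C@@H](OC(=O)CC)CC(C)=C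
F4 | step 6 | methyl (4S)-2-{[(4-methoxybenzyl)oxy]methyl}-6-methyl-3-oxo-4-(propanoyloxy)hept-6-enoate (C2 epimers) | COC(=O)C(COCc1ccc(OC)cc1)C(=O)[C@@H](OC(=O)CC)CC(C)=C
F5 | step 6 | methyl (2Z,4S)-2-{[(4-methoxybenzyl)oxy]methyl}-6-methyl-4-(propanoyloxy)-3-{[(trifluoromethyl)sulfonyl]oxy}hepta-2,6-dienoate | COC(=O)/C(COCc1ccc(OC)cc1)=C(\OS(=O)(=O)C(F)(F)F)[C@@H](OC(=O)CC)CC(C)=C
F6 | step 6 | (1S)-1-[(2S)-4-{[(4-methoxybenzyl)oxy]methyl}-2-[(2S,3R)-3-methyl-3-(4-methylpent-3-en-1-yl)oxiran-2-yl]-5-oxo-2,5-dihydrofuran-3-yl]-3-methylbut-3-en-1-yl propanoate | CCC(=O)O[C@@H](CC(C)=C)C1=C(COCc2ccc(OC)cc2)C(=O)O[C@@H]1[C@@H]3O[C@]3(C)CCC=C(C)C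
F7 | step 6 | (1S)-1-[(2S)-4-(hydroxymethyl)-2-[(2S,3R)-3-methyl-3-(4-methylpent-3-en-1-yl)oxiran-2-yl]-5-oxo-2,5-dihydrofuran-3-yl]-3-methylbut-3-en-1-yl propanoate | CCC(=O)O[C@@H](CC(C)=C)C1=C(CO)C(=O)O[C@@H]1[C@@H]3O[C@]3(C)CCC=C(C)C
F8 | step 7 | (2R,3R)-3-methyl-3-(4-methylpent-3-en-1-yl)oxirane-2-carboxylic acid | CC(C)=CCC[C@@]1(C)O[C@H]1C(O)=O
F9 | step 7 | S-pyridin-2-yl (2R,3R)-3-methyl-3-(4-methylpent-3-en-1-yl)oxirane-2-carbothioate | CC(C)=CCC[C@@]1(C)O[C@H]1C(=O)Sc1ccccn1
F10 | step 7 | methyl (2Z,4S)-2-(acetoxymethyl)-6-methyl-3-{[(2R,3R)-3-methyl-3-(4-methylpent-3-en-1-yl)oxiran-2-yl]carbonyl}-4-(propanoyloxy)hepta-2,6-dienoate | COC(=O)/C(COC(C)=O)=C(\C(=O)[C@@H]1O[C@]1(C)CCC=C(C)C)[C@@H](OC(=O)CC)CC(C)=C
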